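- In the ochre run, E gained from 2.00 min to 3.00 min over E gained in the first 1.00 min is a ratio of 0.420. Yet Q at the middles of those spans stands at a ratio of only 0.710, so E slows faster than Q falls.

| flask | Q | J | G | remark | time |
|---|---|---|---|---|---|
| amber | 0.067 M | 0.50 equiv | 0.052 mol% | run made earlier |  |
| ochre | 0.15 M | 0.50 equiv | 0.052 mol% | run made earlier |  |
| green | 0.10 M | 0.50 equiv | 0.1 mol% | run made earlier |  |
| flask | 0.10 M | 0.500 equiv | 0.052 mol% |  | 5.0 min |

| run | time / min | E / % | Q / % |
|---|---|---|---|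
| amber | 0.500 | 4.1 | 95.9 |
| amber | 1.00 | 8.1 | 89.2 |
| amber | 1.50 | 10.6 | 87.3 |
| amber | 2.00 | 14.5 | 82.1 |
| amber | 2.50 | 17.6 | 78.2 |
| amber | 3.00 | 20.3 | 73.5 |
| ochre | 0.500 | 9.3 | 89.0 |
| ochre | 1.00 | 16.2 | 80.6 |
| ochre | 1.50 | 21.5 | 75.2 |
| ochre | 2.00 | 25.0 | 69.5 |
| ochre | 2.50 | 29.9 | 63.2 |
| ochre | 3.00 | 31.8 | 57.7 |
| green | 0.667 | 12.4 | 82.8 |
| green | 1.33 | 24.7 | 71.3 |
| green | 2.00 | 35.8 | 62.2 |
| green | 2.50 | 38.7 | 56.6 |
| green | 3.00 | 44.6 | 52.8 |

(each reading ± 1 percentage point)

- the E in the flask at 5.0 min, as a percentage of the Q charged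
- the Q in the flask at 5.0 min, as a percentage of the Q charged



- We suppose that each E spends one J, the limiting reagent, so the fraction of J left is j = 1 − 2e, with e the fraction of the Q charged that is E.
- Over the same two moments j has a ratio of 0.494, closer to the E ratio than Q's is. We therefore treat the rate as pseudo-first-order in J.
- The J decay constant, the negative logarithm of j divided by time, comes from the last readings as 0.174 /min in amber and 0.337 /min in ochre. The readings at 1.00 min give 0.177 /min and 0.392 /min, and with a scatter of 1 percentage point we read no trend in time from the two ochre values.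
- A straight line in the Q charge puts the flask's constant at 0.239 /min, which gives our E of 34.8 % at 5.0 min.
- The forecast says E 36 % and Q 52 %, and of the gap between Q lost and E formed it says that it “suggests an intermediate or side path”.
- The flask gives E 36.6 % and Q 56.1 %.

    L → D (k = 0.00380 /s)
    2 Q → X (k = 0.00220 /M/s)
    Z → G + E (k = 16.0 /s)
    Q + L ⇌ Z (K = 5.20 /M, k = 7500 /M/s)
    J + G → L (k = 350 /M/s)

- The flask keeps less of its J than of its Q, 27 % against 56 %. Its J gives a constant of 0.261 /min at 2.50 min and 0.262 /min at 5.0 min, beside our 0.239 /min. For a neighbour flask with 0.17 M of Q, the same line gives 0.376 /min, but its 6.7 % of J left at 5.0 min gives 0.541 /min.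

Readings and results were generated by integration with made-up constants; noise was put on by code.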